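The numbers in the tables are calculated for an exercise; scatter was added.

The easy step came first: in the south-west run substrate turns to product under free catalyst, and I divided the 34 min reading, 0.3198 M, by the substrate charge, 0.400 M. That gave 79.9 %, which I called the clock share: the part of a substrate charge turned by a given time, at a given charge of free catalyst.

| flask | substrate | free catalyst | product | time |
|---|---|---|---|---|
| south-west | 0.400 M | 0.0320 M |  |  |
| south-east | 0.400 M | 0.0480 M |  |  |
| north-east | 0.800 M | 0.0320 M |  |  |
| east | 0.400 M | 0.0320 M | 0.200 M |  |
| south | 0.120 M | 0.0320 M |  | 34 min |

| run | time / min | [product] / M |
|---|---|---|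
| south-west run | 1.4 | 0.0127 |
| south-west run | 2.2 | 0.0265 |
| south-west run | 3.4 | 0.0551 |
| south-west run | 5.4 | 0.1032 |
| south-west run | 8.6 | 0.1687 |
| south-west run | 14 | 0.2351 |
| south-west run | 21 | 0.2814 |
| south-west run | 34 | 0.3198 |
| south-east run | 1.4 | 0.0187 |
| south-east run | 2.2 | 0.0400 |
| south-east run | 3.4 | 0.0761 |
| south-east run | 5.4 | 0.1360 |
| south-east run | 8.6 | 0.2088 |
| south-east run | 14 | 0.2765 |
| south-east run | 21 | 0.3138 |
| south-east run | 34 | 0.3439 |
| north-east run | 1.4 | 0.0235 |
| north-east run | 2.2 | 0.0543 |
| north-east run | 3.4 | 0.1089 |
| north-east run | 5.4 | 0.2053 |
| north-east run | 8.6 | 0.3356 |
| north-east run | 14 | 0.4728 |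
| north-east run | 21 | 0.5652 |
| north-east run | 34 | 0.6399 |
| east run | 1.4 | 0.2136 |
| east run | 2.2 | 0.2287 |
| east run | 3.4 | 0.2542 |
| east run | 5.4 | 0.3037 |
| east run | 8.6 | 0.3684 |
| east run | 14 | 0.4366 |
| east run | 21 | 0.4825 |
| east run | 34 | 0.5213 |

(each reading ± 0.001 M)

- the power of [substrate] that the first rate follows, about the charge of the south-west run; measure it at two percent of substrate made into product (one fixed amount of product, the same in the runs compared)
- the power of [free catalyst] that the first rate follows, about the charge of the south-west run; measure it at two percent of substrate made into product
- product in the south run at 34 min, as a share of the substrate charged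

- Overall: substrate -> product, with free catalyst as catalyst.
- Constant volume, constant temperature.
- An order is taken over about fifteen percent of the charge, up and down.

The north-east run, with twice the substrate and the same free catalyst, stood at 80.0 % at that time. A share that ignores the substrate charge, at fixed free catalyst, is pseudo-first-order behaviour in substrate. The south run has the same 0.0320 M of free catalyst, so I gave it the clock share of its 0.120 M charge.

For the orders I read the early curve. Between the first two south-west readings, product climbed as time to the power 1.63. If early product follows the substrate charge, a fixed amount of product comes sooner at a larger charge, and the rate there follows that charge to the power 0.614. The first south-east reading against the south-west one gave 0.586 for free catalyst. Two percent of the south-west charge is less than the first reading, so both figures rest on an extrapolated curve.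

The weak link was the step down to a charge below those tried, so I reckoned the correction. The north-east share lay 0.038 percentage points above the south-west one, less than the 0.25 points scatter of a south-west share, so I allowed that scatter per doubling of charge. The south run lies 1.74 doublings down, which allowed 0.43 points, and the share stood.

The forecast gave 0.55, 0.52 and 80 %, holding that “conversion at a given time is independent of charge”. Its share matched mine, while my orders came out higher than its two.

The flask gave 0.58, 0.55 and 80.0 %.

    active catalyst + substrate → product + active catalyst (4.428 M⁻¹ min⁻¹)
    free catalyst → active catalyst (0.2478 min⁻¹)
    2 active catalyst → 2 spent catalyst (2.970 M⁻¹ min⁻¹)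

The steps that make and lose active catalyst contain neither substrate nor product, and the loss of active catalyst moves the readings by 63 in units of the scatter, root mean square. The clock share of the south run's charge is 0.0959 M of product. In the east run, the same share of 0.400 M on top of the 0.200 M of added product gives 0.520 M at 34 min, and the reading there was 0.5213 M.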